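The side chain (C1' at the ring to C16') is cut between C9' and C10'. The key step exploits the acyclic C10'(OH)–C11'(OH)(CH3) diol: the C11' oxygen serves as the ring oxygen and leaving group of an oxirane, which makes C10' a carbenoid, while the quinone ring stays masked as its dimethyl ether. The S epoxide of 6-methylhept-5-en-2-one is lithiated at CH2 and trapped by a pinacol boronic ester that carries the aryl diene chain up to C9'. A 1,2-metallate shift then moves C9' from boron to C10', opens the oxirane and leaves a C–B bond for oxidation, so one operation joins the halves and sets the syn diol.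

Key step: step 8

Assumption: LaLi3 tris((S)-binaphthoxide) is taken to deliver the S epoxide 12; should the sense of induction be the opposite, the R ligand is used and nothing else changes.

Step 1
Reactants: 1 4-methoxy-2-methylphenol
Product: 2 2-bromo-4-methoxy-6-methylphenol
Conditions: NBS (1.0 equiv), CH2Cl2, 0 °C → rt
Reagents that add atoms: N-bromosuccinimide O=C1CCC(=O)N1Br
Why: Electrophilic aromatic bromination in which the free hydroxyl is the strongest director and its para position is blocked, so bromine should enter the only open ortho position.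

Step 2
Reactants: 2 2-bromo-4-methoxy-6-methylphenol
Product: 3 1-bromo-2,5-dimethoxy-3-methylbenzene
Conditions: MeI, K2CO3, acetone, reflux
Reagents that add atoms: iodomethane CI
Why: Williamson O-methylation of the phenoxide gives the hydroquinone dimethyl ether that masks the quinone until the end.

Step 3
Reactants: 3 1-bromo-2,5-dimethoxy-3-methylbenzene; 4 geranyl bromide, (2E)-1-bromo-3,7-dimethylocta-2,6-diene
Product: 6 1-[(2E)-3,7-dimethylocta-2,6-dien-1-yl]-2,5-dimethoxy-3-methylbenzene, via aryl Grignard reagent 5 (not isolated)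
Conditions: Mg turnings, THF, 40 °C; then 4, Li2CuCl4 (3 mol %), THF, −10 °C → rt
Reagents that add atoms: none
Why: Copper-catalysed allylic substitution of an aryl Grignard reagent (Kochi-type coupling) on a primary allylic bromide should occur at the α carbon with retention of the E alkene.

Step 4
Reactants: 6 1-[(2E)-3,7-dimethylocta-2,6-dien-1-yl]-2,5-dimethoxy-3-methylbenzene
Product: 7 (2E,6E)-8-(2,5-dimethoxy-3-methylphenyl)-2,6-dimethylocta-2,6-dien-1-ol
Conditions: SeO2 (0.3 equiv), t-BuOOH (5.5 M in decane, 2.5 equiv), salicylic acid (0.1 equiv), CH2Cl2, 0 °C → rt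
Reagents that add atoms: tert-butyl hydroperoxide CC(C)(C)OO (terminal oxidant), its oxygen relayed by catalytic selenium dioxide O=[Se]=O
Why: Riley-type allylic oxidation (ene reaction, then [2,3]-sigmatropic shift) is selective for the E methyl group of the terminal trisubstituted alkene and should give the E allylic alcohol.

Step 5
Reactants: 7 (2E,6E)-8-(2,5-dimethoxy-3-methylphenyl)-2,6-dimethylocta-2,6-dien-1-ol
Product: 8 1-[(2E,6E)-8-bromo-3,7-dimethylocta-2,6-dien-1-yl]-2,5-dimethoxy-3-methylbenzene
Conditions: CBr4, PPh3, CH2Cl2, 0 °C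
Reagents that add atoms: carbon tetrabromide BrC(Br)(Br)Br
Why: Appel bromination converts the primary allylic alcohol into the bromide under neutral conditions without allylic transposition.

Step 6
Reactants: 8 1-[(2E,6E)-8-bromo-3,7-dimethylocta-2,6-dien-1-yl]-2,5-dimethoxy-3-methylbenzene; 9 2,2'-methylenebis(4,4,5,5-tetramethyl-1,3,2-dioxaborolane)
Product: 10 2-[(3E,7E)-9-(2,5-dimethoxy-3-methylphenyl)-3,7-dimethylnona-3,7-dien-1-yl]-4,4,5,5-tetramethyl-1,3,2-dioxaborolane
Conditions: 9 (1.5 equiv), NaOt-Bu (1.5 equiv), THF, rt; then 8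
Reagents that add atoms: none
Why: Deborylative alkylation of the geminal bis(boronate): alkoxide attack on one boron releases an α-boryl carbanion that displaces the primary allylic bromide (SN2) and so adds the C9' methylene with its boronic ester.

Step 7
Reactants: 11 6-methylhept-5-en-2-one
Product: 12 (2S)-2-methyl-2-(4-methylpent-3-en-1-yl)oxirane
Conditions: Me3S(O)I, NaH, THF/DMSO (ylide); LaLi3[(S)-binaphthoxide]3 (5 mol %), (2,4,6-(MeO)3C6H2)3P=O (5 mol %), 5 Å MS, THF, rt
Reagents that add atoms: trimethylsulfoxonium iodide C[S+](C)(C)=O.[I-]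
Why: Catalytic asymmetric Corey–Chaykovsky epoxidation, in which the lanthanum–lithium binaphthoxide binds the methyl ketone and the ylide and directs methylene transfer to one enantioface, sets the C11' stereocentre; the isolated alkene is inert to the ylide.

Step 8
Reactants: 10 2-[(3E,7E)-9-(2,5-dimethoxy-3-methylphenyl)-3,7-dimethylnona-3,7-dien-1-yl]-4,4,5,5-tetramethyl-1,3,2-dioxaborolane; 12 (2S)-2-methyl-2-(4-methylpent-3-en-1-yl)oxirane
Product: 16 (6S,7S,10E,14E)-16-(2,5-dimethoxy-3-methylphenyl)-2,6,10,14-tetramethyl-6-(triethylsilyloxy)hexadeca-2,10,14-trien-7-ol, via oxiranyllithium 13 (not isolated), via lithium boronate 14 (not isolated), via silyloxy boronic ester 15 (not isolated)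
Conditions: LiTMP (1.5 equiv) added to 10 and 12 (1.5 equiv), THF, −30 °C; Et3SiOTf, −78 °C → rt; then NaOH (2 M aq), H2O2 (30% aq), THF, 0 °C
Reagents that add atoms: triethylsilyl trifluoromethanesulfonate CC[Si](CC)(CC)OS(=O)(=O)C(F)(F)F; hydrogen peroxide OO
Why: LiTMP removes the oxirane hydrogen of 12 that is cis to the methyl group (trans to the 4-methylpent-3-enyl chain), the oxiranyllithium 13 is trapped at once by 10 with retention to give boronate 14, and Et3SiOTf then activates the ring oxygen so that the C9' methylene migrates from boron to C10' anti to the breaking C10'–O bond to give 15, whose C–B bond is oxidised with retention. The closest known reaction type is the lithiation–borylation of α-lithiated terminal epoxides with pinacol boronic esters (a Matteson-type 1,2-metallate rearrangement), which unites two nucleophilic carbons through the carbenoid character of C10' and turns boronic esters into syn-1,2-diols. No ring is closed; the oxirane ring is opened. C11' (S) comes unchanged from 12, and C10' (S) is fixed stereospecifically by retention (borylation), inversion (migration) and retention (oxidation), so that lithium cis to methyl translates into the 10'S,11'S syn diol. The step needs selection between the two diastereotopic oxirane hydrogens, which the bulk of the amide should steer to the face of the smaller methyl group, and deprotonation of the oxirane rather than of the ArCH2–CH= position of 10, which lithium coordination to the oxirane oxygen, the low temperature and the in situ capture should secure. Only the primary alkyl group migrates, since the pinacol oxygens do not.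

Step 9
Reactants: 16 (6S,7S,10E,14E)-16-(2,5-dimethoxy-3-methylphenyl)-2,6,10,14-tetramethyl-6-(triethylsilyloxy)hexadeca-2,10,14-trien-7-ol
Product: 17 2-[(2E,6E,10S,11S)-10-hydroxy-3,7,11,15-tetramethyl-11-(triethylsilyloxy)hexadeca-2,6,14-trien-1-yl]-6-methylcyclohexa-2,5-diene-1,4-dione
Conditions: (NH4)2Ce(NO3)6 (2.5 equiv), MeCN/H2O (3:1), 0 °C, 15 min
Reagents that add atoms: water O
Why: Oxidative demethylation of the 1,4-dimethoxyarene (two single-electron oxidations, water attack, loss of methanol) gives the 1,4-benzoquinone, and with the tertiary oxygen silylated no free vicinal diol is exposed to the oxidant.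

Step 10
Reactants: 17 2-[(2E,6E,10S,11S)-10-hydroxy-3,7,11,15-tetramethyl-11-(triethylsilyloxy)hexadeca-2,6,14-trien-1-yl]-6-methylcyclohexa-2,5-diene-1,4-dione
Product: 18 2-[(2E,6E,10S,11S)-10,11-dihydroxy-3,7,11,15-tetramethylhexadeca-2,6,14-trien-1-yl]-6-methylcyclohexa-2,5-diene-1,4-dione
Conditions: HF (48% aq), MeCN, 0 °C
Reagents that add atoms: none
Why: Fluoride-mediated cleavage of the triethylsilyl ether under mildly acidic conditions, which the quinone, the trisubstituted alkenes and the diol should tolerate, frees the tertiary hydroxyl without touching either stereocentre.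

Compound list
1 | 4-methoxy-2-methylphenol | Oc1ccc(OC)cc1C | starting material
2 | 2-bromo-4-methoxy-6-methylphenol | Oc1c(Br)cc(OC)cc1C | intermediate
3 | 1-bromo-2,5-dimethoxy-3-methylbenzene | COc1cc(Br)c(OC)c(C)c1 | intermediate
4 | geranyl bromide, (2E)-1-bromo-3,7-dimethylocta-2,6-diene | CC(C)=CCC/C(C)=C/CBr | starting material
5 | (2,5-dimethoxy-3-methylphenyl)magnesium bromide | COc1cc([Mg]Br)c(OC)c(C)c1 | intermediate (not isolated)
6 | 1-[(2E)-3,7-dimethylocta-2,6-dien-1-yl]-2,5-dimethoxy-3-methylbenzene | CC(C)=CCC/C(C)=C/Cc1cc(OC)cc(C)c1OC | intermediate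
7 | (2E,6E)-8-(2,5-dimethoxy-3-methylphenyl)-2,6-dimethylocta-2,6-dien-1-ol | OC/C(C)=C/CC/C(C)=C/Cc1cc(OC)cc(C)c1OC | intermediate
8 | 1-[(2E,6E)-8-bromo-3,7-dimethylocta-2,6-dien-1-yl]-2,5-dimethoxy-3-methylbenzene | BrC/C(C)=C/CC/C(C)=C/Cc1cc(OC)cc(C)c1OC | intermediate
9 | 2,2'-methylenebis(4,4,5,5-tetramethyl-1,3,2-dioxaborolane) | CC1(C)OB(CB2OC(C)(C)C(C)(C)O2)OC1(C)C | starting material
10 | 2-[(3E,7E)-9-(2,5-dimethoxy-3-methylphenyl)-3,7-dimethylnona-3,7-dien-1-yl]-4,4,5,5-tetramethyl-1,3,2-dioxaborolane | CC1(C)OB(CC/C(C)=C/CC/C(C)=C/Cc2cc(OC)cc(C)c2OC)OC1(C)C | intermediate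
11 | 6-methylhept-5-en-2-one | CC(=O)CCC=C(C)C | starting material
12 | (2S)-2-methyl-2-(4-methylpent-3-en-1-yl)oxirane | CC(C)=CCC[C@@]1(C)CO1 | intermediate
13 | [(2S,3S)-3-methyl-3-(4-methylpent-3-en-1-yl)oxiran-2-yl]lithium, lithium cis to the methyl group | CC(C)=CCC[C@@]1(C)[C@H]([Li])O1 | intermediate (not isolated)
14 | lithium boronate complex of 13 with 10: boron carries the pinacolato group, the C9' alkyl chain and the oxiranyl carbon C10' (boron cis to the methyl group) | CC(C)=CCC[C@@]1(C)[C@H]([B-]2(CC/C(C)=C/CC/C(C)=C/Cc3cc(OC)cc(C)c3OC)OC(C)(C)C(C)(C)O2)O1.[Li+] | intermediate (not isolated)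
15 | 2-[(6S,7S,10E,14E)-16-(2,5-dimethoxy-3-methylphenyl)-2,6,10,14-tetramethyl-6-(triethylsilyloxy)hexadeca-2,10,14-trien-7-yl]-4,4,5,5-tetramethyl-1,3,2-dioxaborolane | CC(C)=CCC[C@](C)(O[Si](CC)(CC)CC)[C@@H](B1OC(C)(C)C(C)(C)O1)CC/C(C)=C/CC/C(C)=C/Cc2cc(OC)cc(C)c2OC | intermediate (not isolated)
16 | (6S,7S,10E,14E)-16-(2,5-dimethoxy-3-methylphenyl)-2,6,10,14-tetramethyl-6-(triethylsilyloxy)hexadeca-2,10,14-trien-7-ol | CC(C)=CCC[C@](C)(O[Si](CC)(CC)CC)[C@@H](O)CC/C(C)=C/CC/C(C)=C/Cc1cc(OC)cc(C)c1OC | intermediate
17 | 2-[(2E,6E,10S,11S)-10-hydroxy-3,7,11,15-tetramethyl-11-(triethylsilyloxy)hexadeca-2,6,14-trien-1-yl]-6-methylcyclohexa-2,5-diene-1,4-dione | CC(C)=CCC[C@](C)(O[Si](CC)(CC)CC)[C@@H](O)CC/C(C)=C/CC/C(C)=C/CC1=CC(=O)C=C(C)C1=O | intermediate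
18 | 2-[(2E,6E,10S,11S)-10,11-dihydroxy-3,7,11,15-tetramethylhexadeca-2,6,14-trien-1-yl]-6-methylcyclohexa-2,5-diene-1,4-dione | CC(C)=CCC[C@](C)(O)[C@@H](O)CC/C(C)=C/CC/C(C)=C/CC1=CC(=O)C=C(C)C1=O | target

Total step count: 10. Longest linear sequence: 9 steps (steps 1 to 6, then 8 to 10); step 7 supplies the second fragment.

Steps most likely to fail

Step 8. The amide may select poorly between the two diastereotopic oxirane hydrogens (methyl against a CH2 chain on the neighbouring carbon), so that the C10' epimer forms alongside; lateral deprotonation of 10 or β-elimination of the oxirane may also consume base. The fallback sets out from 16, taken as the mixture of C10' epimers, and comes back at 16: the stereocentre is set by reagent control instead of by the lithiation. Oxidation with Dess–Martin periodinane (NaHCO3, CH2Cl2) should converge both epimers on the α-silyloxy ketone (6S,10E,14E)-16-(2,5-dimethoxy-3-methylphenyl)-2,6,10,14-tetramethyl-6-(triethylsilyloxy)hexadeca-2,10,14-trien-7-one F1, in which C11' is untouched. Corey–Bakshi–Shibata reduction with the (R)-2-methyl-oxazaborolidine and BH3·SMe2 (toluene, −20 °C), with the fully substituted C11' as the large group, should then return 16 as the 10'S epimer.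

Step 4. Oxidation may run on to the enal or attack the allylic positions of the inner alkene, so that site selectivity and conversion suffer. The fallback sets out from 6 and comes back at 7: the E allylic alcohol is built by cleavage and olefination instead of C–H oxidation. NBS in THF/H2O (0 °C) should give the terminal bromohydrin (6E)-3-bromo-8-(2,5-dimethoxy-3-methylphenyl)-2,6-dimethyloct-6-en-2-ol F2 (racemic). K2CO3 in MeOH closes it to the epoxide 2-[(3E)-5-(2,5-dimethoxy-3-methylphenyl)-3-methylpent-3-en-1-yl]-3,3-dimethyloxirane F3. HIO4·2H2O (THF/Et2O) cleaves it to the aldehyde (4E)-6-(2,5-dimethoxy-3-methylphenyl)-4-methylhex-4-enal F4. Wittig reaction with ethyl 2-(triphenylphosphoranylidene)propanoate (CH2Cl2, rt) gives the enoate ethyl (2E,6E)-8-(2,5-dimethoxy-3-methylphenyl)-2,6-dimethylocta-2,6-dienoate F5. Reduction with i-Bu2AlH (CH2Cl2, −78 °C) returns 7.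

Step 7. Enantioface discrimination of an aliphatic methyl ketone (methyl against a CH2 chain) may be insufficient, which would carry the wrong C11' configuration into the key step. The fallback does not start from a numbered compound: 11 is replaced by 2-methylprop-2-en-1-ol and 1-bromo-3-methylbut-2-ene, and the route is rejoined at 12. The dianion of 2-methylprop-2-en-1-ol (n-BuLi, TMEDA, Et2O) is alkylated with 1-bromo-3-methylbut-2-ene to give 6-methyl-2-methylidenehept-5-en-1-ol F6. Sharpless asymmetric epoxidation (Ti(OiPr)4, L-(+)-diisopropyl tartrate, t-BuOOH, 4 Å MS, CH2Cl2, −20 °C) acts only on the allylic alcohol alkene and should give [(2S)-2-(4-methylpent-3-en-1-yl)oxiran-2-yl]methanol F7. LiAlH4 (THF, 0 °C) opens the oxirane at its CH2 to give (2S)-2,6-dimethylhept-5-ene-1,2-diol F8. TsCl in pyridine gives the primary sulfonate (2S)-2-hydroxy-2,6-dimethylhept-5-en-1-yl 4-methylbenzenesulfonate F9, and K2CO3 in MeOH closes it to 12 without touching the stereocentre.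

Further compounds
F1 | step 8 | (6S,10E,14E)-16-(2,5-dimethoxy-3-methylphenyl)-2,6,10,14-tetramethyl-6-(triethylsilyloxy)hexadeca-2,10,14-trien-7-one | CC(C)=CCC[C@](C)(O[Si](CC)(CC)CC)C(=O)CC/C(C)=C/CC/C(C)=C/Cc1cc(OC)cc(C)c1OC
F2 | step 4 | (6E)-3-bromo-8-(2,5-dimethoxy-3-methylphenyl)-2,6-dimethyloct-6-en-2-ol (racemic) | CC(C)(O)C(Br)CC/C(C)=C/Cc1cc(OC)cc(C)c1OC
F3 | step 4 | 2-[(3E)-5-(2,5-dimethoxy-3-methylphenyl)-3-methylpent-3-en-1-yl]-3,3-dimethyloxirane (racemic) | CC1(C)OC1CC/C(C)=C/Cc2cc(OC)cc(C)c2OC
F4 | step 4 | (4E)-6-(2,5-dimethoxy-3-methylphenyl)-4-methylhex-4-enal | O=CCC/C(C)=C/Cc1cc(OC)cc(C)c1OC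
F5 | step 4 | ethyl (2E,6E)-8-(2,5-dimethoxy-3-methylphenyl)-2,6-dimethylocta-2,6-dienoate | CCOC(=O)/C(C)=C/CC/C(C)=C/Cc1cc(OC)cc(C)c1OC
F6 | step 7 | 6-methyl-2-methylidenehept-5-en-1-ol | C=C(CO)CCC=C(C)C
F7 | step 7 | [(2S)-2-(4-methylpent-3-en-1-yl)oxiran-2-yl]methanol | CC(C)=CCC[C@]1(CO)CO1
F8 | step 7 | (2S)-2,6-dimethylhept-5-ene-1,2-diol | CC(C)=CCC[C@](C)(O)CO
F9 | step 7 | (2S)-2-hydroxy-2,6-dimethylhept-5-en-1-yl 4-methylbenzenesulfonate | CC(C)=CCC[C@](C)(O)COS(=O)(=O)c1ccc(C)cc1
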